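The runs come from a simulation with made-up constants, and the scatter is random.

Keep the books on the reagent of the flask, entry by entry, until nothing is left to book.

| flask | substrate | reagent | remark | time |
|---|---|---|---|---|
| east | 0.25 M (fed, over 20 s) | 0.39 M | run made earlier |  |
| south-east | 0.25 M (fed, over 20 s) | 0.61 M | run made earlier |  |
| flask | 0.25 M (fed, over 20 s) | 0.275 M |  | 20 min |

| run | time / min | double product / % | first product / % |
|---|---|---|---|
| east | 2.00 | 71 | 3 |
| east | 4.00 | 71 | 0 |
| east | 10.0 | 70 | 2 |
| east | 25.0 | 74 | 0 |
| south-east | 2.00 | 98 | 1 |
| south-east | 4.00 | 100 | 0 |
| south-east | 10.0 | 100 | 0 |
| south-east | 25.0 | 100 | 0 |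

(standard deviation of a reading: 1.5 percentage points)

- the reaction counts as stopped when no species that holds the substrate changes by six tenths of a point or more over the second half of the time

* the state of affairs at 20 min: stopped, and by what, or still going (it is still moving / the reagent has run out first / all of the substrate has reacted)
* the double product standing at 20 min, as a percentage of the substrate charged

Each double product takes two reagent, so use perfect pairing as the zero of the scale. In the east run that would give 78.0% of double product, but the four readings average 71.5%, each with a scatter of 1.5 percentage points.

The east books then run like this. 0.39 M of reagent comes in, and double product takes 0.358 M. First product reads 0% at 25.0 min, so it gets no entry. That leaves, as a reading, 0.0325 M of stray reagent, meaning reagent charged that does not stand in double product. In the south-east run the surplus of 0.110 M is larger than this, and double product reads 100%.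

In the flask, reagent is the limiting reagent: 0.275 M is less than the 0.500 M that full doubling asks. Perfect pairing would give 55.0%. Take off the stray amount, halve what remains, and my figure is 48.5%. The east readings are flat from 2.00 min, earlier than 20 min, so I expect this flask to have stopped by then.

The forecast, the reagent has run out first with 49.5%, stands 1 point above my figure and says “The reagent runs out within minutes”.

At 20 min in the flask, the reagent has run out first, with 0% of its charge left, and double product stands at 47.2%, 1.3 points below my figure.

    substrate + reagent → first product (k = 1.21 L mol⁻¹ s⁻¹)
    substrate + reagent → other mono adduct (k = 0.0579 L mol⁻¹ s⁻¹)
    reagent + first product → double product (k = 3.58 L mol⁻¹ s⁻¹)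
    reagent + other mono adduct → double product (k = 0.0985 L mol⁻¹ s⁻¹)
    first product → over-reaction product A (k = 0.00333 s⁻¹)
    first product → over-reaction product B (k = 3.67 × 10⁻⁵ s⁻¹)
    substrate + first product → side product (k = 0.218 L mol⁻¹ s⁻¹)

Booked the same way, the stray reagent of the flask is 0.0390 M, against 0.0325 M from the east run. In the flask at 0.172 min, first product went on to double product 45 times as fast as into side product, yet the turnover into side product was half done at 0.746 min, later than the 0.172 min of the step from substrate to first product. Side product, which counts as two in its percentage, stands in the flask at 21.6% at 20.0 min. In the neighbour flask with 0.17 M of reagent, taking off 0.0325 M gives 27.5% of double product, and that flask stands at 26.2%.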